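**Numbering used throughout.** 1 phenol starting material; 2 iodophenol; 3 aryl iodide with allyl ether; 4 diethyl malonate; 5 aryl malonate; 6 diol; 7 racemic mono-silyl ether; 8 racemic aldehyde (precursor of the key step); 9 dibenzoyl peroxide; 10 (2S)-α-benzoyloxy aldehyde (product of the key step); 11 alcohol; 12 tosylate; 13 tertiary alkoxide; 14 silyl-protected oxirane; 15 oxiranylmethanol; 16 isovalerate; 17 free phenol; 18 target. Ar = 5-methoxy-4-methyl-2-(prop-2-enyloxy)phenyl.

## Analysis of the target

The target 18 is a 1,2,4,5-tetrasubstituted benzene: an aryl (E)-2-methylbut-2-enoate (tiglate) at C1, an oxiran-2-yl group at C2, OCH3 at C4 and CH3 at C5. The arene is therefore a hydroquinone monomethyl ether, and the oxirane is the only ring besides the benzene. The single stereocentre is the fully substituted oxirane carbon (R). It carries the aryl ring, the ring oxygen, the ring CH2 and a CH2O arm esterified with 3-methylbutanoic acid. The E double bond of the tiglate is the only other stereo element and is brought in intact. The two one-carbon arms on the stereocentre differ only in what their oxygen is bound to, and there is no neighbouring stereocentre from which to relay, so the absolute configuration has to come from a reagent or catalyst. The sensitive groups are: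

- the tertiary benzylic oxirane on an oxygen-rich arene, which is labile to acid, Lewis acid and a neighbouring free phenol;
- the aryl ester, which survives neither alkoxide nor hydride;
- the alkyl ester;
- the enoate, which can deconjugate under base.

This fixes the order of events: reductions and alkoxide chemistry first, oxirane closure late under mild base, the two esters afterwards, the aryl ester last. The strategy rests on the fact that the stereocentre is the α-carbon of a 2-aryl-3-oxypropanal. The ring CH2 is a former aldehyde carbon and the ring oxygen a former α-acyloxy group. In that aldehyde the benzylic α-C–H is enolisable, so its configuration can be erased and then set by a catalyst.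

## Retrosynthetic reasoning

**18 to 16 (through 17).** The aryl O–C(=O) bond of the tiglate is cut first, because it is the bond least tolerant of base and nucleophiles and must be made last. The phenol is carried as the allyl ether 16, which is inert to hydride, fluoride, carbonate and the amine catalyst and is removed under neutral conditions with zerovalent palladium. The free phenol 17 is not stored, because a phenol next to the benzylic oxirane can open it.

**16 to 15 to 14.** The alkyl ester C–O bond and then the Si–O bond are cut. The isovalerate cannot be present when the benzoate is methanolysed, so it follows oxirane formation. The silyl ether is what distinguishes the two arms from the moment they become different.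

**14 to 12 (through 13).** The oxirane CH2–O bond is cut. In the forward sense the oxygen already sitting on the stereocentre displaces a primary sulfonate, so no bond to the stereocentre is made or broken and the configuration of 12 is carried over unchanged. The benzoate of 12 is a latent alkoxide, released as 13 only once the leaving group is in place.

**12 to 11 to 10.** These are functional-group changes: sulfonate from alcohol, alcohol from aldehyde. The aldehyde carbon of 10 becomes the oxirane CH2 and the silyloxymethyl arm becomes the isovalerate arm. This assignment of roles decides that 10 must be 2S.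

**10 to 8 and 9.** This is the key disconnection, the quaternary C–O bond. It is cut here because it is the one bond at the stereocentre whose formation can be coupled with erasure of the stereocentre in the precursor: 8 has an acidic benzylic α-hydrogen, and condensation with an amine turns both enantiomers into one planar enamine. What is gained is that a racemic precursor suffices and can in principle be converted completely into one enantiomer. The forward reaction must control the enamine geometry and the face of attack on 9, and C–O bond formation must be faster than β-elimination of the silyloxy group.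

**8 to 7 to 6.** The oxidation level is adjusted, and the Si–O bond of 7 is cut to the diol 6. Its two arms are equivalent, so monosilylation needs only mono-versus-bis selectivity, and the racemic nature of 7 is of no consequence.

**6 to 5 to 3 and 4.** Both ester groups are traced back to the malonate 5, and the aryl–C bond is cut between the ring and the malonate carbon. Coupling of 3 with 4 brings in the three-carbon unit with both arms at the same oxidation level in one C–C bond formation. Copper catalysis is preferred to palladium because of the allyl ether.

**3 to 2 to 1.** The O–allyl bond and the C–I bond are cut. In 1 the free hydroxyl group directs iodination to the ortho position that is also para to the methyl group, which is the position the three-carbon unit must occupy.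

## Alternatives that were turned down

**Alternative 1:** The benzene ring itself is taken apart into three pieces. In the forward key step the alkenyl(methoxy)carbene complex of zerovalent chromium A2, the enantiopure alkynyl oxirane A3 and one carbonyl ligand combine in a Dötz benzannulation to give the phenol A1, which is identical with 17.
- *For:* it is convergent, the regiochemistry of the benzannulation places all four ring substituents correctly, the isovalerate is already in place, and only the phenol acylation remains. On convergence and on the length of the endgame it is stronger than the chosen route.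
- *Against:* the quaternary stereocentre is not created but imported. A3 is a small 2,2-disubstituted oxirane with the same kind of centre, and it needs its own asymmetric synthesis. A propargylic oxirane must also survive warm, electron-rich chromium intermediates that can open it. The product appears as the free ortho-hydroxyaryl oxirane, the most fragile species of the whole series, and as a hydroquinone monoether that any oxidative decomplexation would take to the quinone. Chromium is used stoichiometrically.
- *Comparison:* the chosen strategy creates the stereocentre by catalysis on a robust open-chain aldehyde and never isolates 17.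

**Alternative 2:** The quaternary C–CH2OH bond is cut. The (R)-aryl oxirane A5 is deprotonated at its benzylic oxirane C–H with an alkyllithium–diamine base at very low temperature, and the oxiranyllithium adds to formaldehyde A6 with retention to give A4, the silyl analogue of 15.
- *For:* it is direct, A5 is a monosubstituted aryl oxirane of a well-served class, and A4 is only three operations from the target. In step count it is clearly stronger.
- *Against:* the aryl group is electron-rich and carries an ortho silyloxy group. The anion is therefore poorly stabilised and slow to form. Ortho-lithiation next to the methoxy group and lithiation of the aryl methyl group compete. A 1,4-shift of silicon from the phenolic oxygen to the carbanion is likely. The carbenoid character of the oxiranyllithium threatens both its lifetime and its configuration.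
- *Comparison:* in the chosen strategy the stereocentre, once formed, is a fully substituted carbon that never again passes through a reactive intermediate.

**Alternative 3:** The oxirane is cut at the quaternary C–CH2 bond and the CH2–O bond. Dimethylsulfoxonium methylide A9 transfers a methylene group to the ketone A8 under the chiral catalyst A10, LaLi3(binaphthoxide)3, in an asymmetric Corey–Chaykovsky reaction. The product A7 is identical with 14.
- *For:* it is the shortest of all. A8 is one or two steps from 3, and 14 would be reached in about half the steps of the chosen route. On step economy it is clearly stronger.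
- *Against:* this catalyst type tells the two ketone substituents apart mainly by size and is at its best with methyl ketones. Here it must choose between an ortho-alkoxyaryl group and a CH2OSi group, both large and both Lewis basic. Chelation of the α-silyloxy ketone and of the allyloxy oxygen to the oxophilic trivalent lanthanum can change the binding mode. The twisted ortho-substituted aryl ketone is a slow electrophile, and the basic ylide can enolise the α-oxy ketone.
- *Comparison:* in the chosen strategy the two competing groups on the enamine carbon, a conjugating aryl ring and an sp3 CH2OSi arm, differ electronically as well as sterically. In addition, the benzoates 11 and 12 would allow the enantiopurity to be raised by recrystallisation should they be crystalline.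

Key step: step 7

Assumption: the cinchona primary amine in step 7 is chosen to be the pseudoenantiomer whose enamine is attacked on the face that leads to (2S)-10; the sense is checked in the first run.

## Route

Step 1
Reactants: 1 4-methoxy-3-methylphenol
Product: 2 2-iodo-4-methoxy-5-methylphenol
Conditions: NIS, TsOH·H2O (10 mol %), MeCN, 0 °C → rt
Reagents that add atoms: N-iodosuccinimide, O=C1CCC(=O)N1I
Why: Electrophilic aromatic iodination; the free OH is the strongest director, its para position is blocked by OCH3, and of the two ortho positions the one between OH and C–CH3 is hindered, so iodine should enter at the ortho position that is also para to the methyl group.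

Step 2
Reactants: 2 2-iodo-4-methoxy-5-methylphenol
Product: 3 1-iodo-5-methoxy-4-methyl-2-(prop-2-enyloxy)benzene (Ar–I)
Conditions: allyl bromide, K2CO3, DMF, rt
Reagents that add atoms: 3-bromoprop-1-ene, C=CCBr
Why: Williamson ether synthesis of a phenoxide with a reactive allylic bromide; the allyl ether tolerates every later reagent up to the deliberate removal with zerovalent palladium.

Step 3
Reactants: 3 1-iodo-5-methoxy-4-methyl-2-(prop-2-enyloxy)benzene; 4 diethyl propanedioate (diethyl malonate)
Product: 5 diethyl 2-Ar-propanedioate
Conditions: CuI (10 mol %), pyridine-2-carboxylic acid (20 mol %), Cs2CO3, 1,4-dioxane, 70 °C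
Reagents that add atoms: none
Why: Copper-catalysed α-arylation of a malonate (Ullmann–Hurtley type); the picolinate-ligated monovalent copper malonate couples with aryl iodides under mild conditions, and copper, unlike palladium, does not ionise the aryl allyl ether.

Step 4
Reactants: 5 diethyl 2-Ar-propanedioate
Product: 6 2-Ar-propane-1,3-diol
Conditions: LiAlH4, THF, 0 °C → rt (malonate added to the hydride)
Reagents that add atoms: none
Why: Hydride reduction of both esters to the 2-aryl-1,3-diol; inverse addition into excess hydride at 0 °C favours reduction over deprotonation of the acidic malonate C–H.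

Step 5
Reactants: 6 2-Ar-propane-1,3-diol
Product: 7 racemic 3-[tert-butyl(dimethyl)silyl]oxy-2-Ar-propan-1-ol
Conditions: NaH (1.0 equiv), THF, 0 °C → rt; then TBSCl (1.0 equiv)
Reagents that add atoms: tert-butyl(chloro)dimethylsilane, CC(C)(C)[Si](C)(C)Cl
Why: Monosilylation of a symmetric diol through its sparingly soluble monosodium alkoxide, which reacts once; the stereocentre arises here as a racemate, which is acceptable because step 7 erases it.

Step 6
Reactants: 7 racemic 3-[tert-butyl(dimethyl)silyl]oxy-2-Ar-propan-1-ol
Product: 8 racemic 3-[tert-butyl(dimethyl)silyl]oxy-2-Ar-propanal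
Conditions: Dess–Martin periodinane, NaHCO3, CH2Cl2, 0 °C → rt; used crude
Reagents that add atoms: none
Why: Dess–Martin oxidation of a primary alcohol under buffered, base-free conditions, which should spare the aldehyde from β-elimination of the silyloxy group.

Step 7
Reactants: 8 racemic 3-[tert-butyl(dimethyl)silyl]oxy-2-Ar-propanal; 9 dibenzoyl peroxide
Product: 10 (2S)-1-[tert-butyl(dimethyl)silyl]oxy-2-Ar-3-oxopropan-2-yl benzoate
Conditions: 9-amino-9-deoxy-epi-quinidine or 9-amino-9-deoxy-epi-quinine (20 mol %, the pseudoenantiomer that gives (2S)-10), Cl3CCO2H (40 mol %), 2,6-di-tert-butyl-4-methylphenol (10 mol %), THF, 25 °C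
Reagents that add atoms: none
Why: The primary amine of the catalyst condenses with 8 to an iminium ion that loses the acidic benzylic α-proton, so both enantiomers of 8 drain into one aryl-conjugated enamine and the racemate is converted stereoconvergently rather than resolved. The nucleophilic enamine carbon attacks the weak O–O bond of 9, benzoate leaves, and hydrolysis of the α-benzoyloxy iminium ion returns the catalyst and releases 10; one C–O bond is formed and no ring is closed. The closest known reaction type is the cinchona-primary-amine-catalysed α-benzoyloxylation of α-branched 2-aryl aldehydes with dibenzoyl peroxide, applied here to a substrate with a β-silyloxy group. The one new stereocentre, the quaternary C2, is controlled by the catalyst: the peroxide is hydrogen-bonded to the protonated quinuclidine, which lies over one face of the enamine, and the pseudoenantiomer is chosen to give 2S. This control presupposes a single enamine geometry, which the substrate should secure because the conjugating, ortho-substituted aryl ring takes the position anti to nitrogen and leaves the slimmer CH2OSi arm next to the N–H. The step also needs chemoselectivity, since C–O bond formation must outrun loss of silanolate from the enamine; the poor leaving group, the acid-buffered medium and ambient temperature favour this, and the phenolic inhibitor suppresses radical decomposition of the peroxide. The product has no α-hydrogen, so it can neither racemise nor react a second time.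

Step 8
Reactants: 10 (2S)-1-[tert-butyl(dimethyl)silyl]oxy-2-Ar-3-oxopropan-2-yl benzoate
Product: 11 (2R)-1-[tert-butyl(dimethyl)silyl]oxy-3-hydroxy-2-Ar-propan-2-yl benzoate
Conditions: NaBH4, MeOH/THF, −20 → 0 °C, short reaction time, NH4Cl quench
Reagents that add atoms: none
Why: Borohydride reduction of an aldehyde is chemoselective over the benzoate at low temperature; the stereocentre is untouched (the descriptor changes only through the priority rules), and cold, brief conditions should prevent acyl and silyl shifts.

Step 9
Reactants: 11 (2R)-1-[tert-butyl(dimethyl)silyl]oxy-3-hydroxy-2-Ar-propan-2-yl benzoate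
Product: 12 (2S)-1-[tert-butyl(dimethyl)silyl]oxy-2-Ar-3-[(4-methylphenyl)sulfonyloxy]propan-2-yl benzoate
Conditions: TsCl, Et3N, DMAP (cat.), CH2Cl2, 0 °C → rt
Reagents that add atoms: 4-methylbenzenesulfonyl chloride, Cc1ccc(cc1)S(Cl)(=O)=O
Why: DMAP-catalysed sulfonylation of the only free hydroxyl group; the tertiary oxygen stays masked as the benzoate, so the oxirane cannot close prematurely.

Step 10
Reactants: 12 (2S)-1-[tert-butyl(dimethyl)silyl]oxy-2-Ar-3-[(4-methylphenyl)sulfonyloxy]propan-2-yl benzoate
Product: 14 tert-butyl{[(2R)-2-Ar-oxiran-2-yl]methoxy}dimethylsilane, via tertiary alkoxide 13 (not isolated)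
Conditions: K2CO3, MeOH/THF, 0 °C → rt
Reagents that add atoms: none
Why: Methanolysis (transesterification) of the benzoate releases alkoxide 13, which displaces the neighbouring tosylate in a 3-exo-tet Williamson closure; the C–O bond at the stereocentre is never broken, so the configuration of 12 is retained.

Step 11
Reactants: 14 tert-butyl{[(2R)-2-Ar-oxiran-2-yl]methoxy}dimethylsilane
Product: 15 [(2S)-2-Ar-oxiran-2-yl]methanol
Conditions: Bu4NF, THF, 0 °C
Reagents that add atoms: none
Why: Fluoride-mediated cleavage of the Si–O bond under non-acidic conditions; a Payne rearrangement of the resulting 2,3-epoxy alkoxide would be degenerate and return the same enantiomer, so the configuration is safe.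

Step 12
Reactants: 15 [(2S)-2-Ar-oxiran-2-yl]methanol
Product: 16 [(2R)-2-Ar-oxiran-2-yl]methyl 3-methylbutanoate
Conditions: (iPrCH2CO)2O, Et3N, DMAP (cat.), CH2Cl2, 0 °C
Reagents that add atoms: 3-methylbutanoic anhydride, CC(C)CC(=O)OC(=O)CC(C)C
Why: DMAP-catalysed acyl transfer from an anhydride to a primary alcohol; the medium stays basic and halide-free, which should protect the acid-labile benzylic oxirane.

Step 13
Reactants: 16 [(2R)-2-Ar-oxiran-2-yl]methyl 3-methylbutanoate
Product: 18 2-[(2R)-2-{[(3-methylbutanoyl)oxy]methyl}oxiran-2-yl]-4-methoxy-5-methylphenyl (2E)-2-methylbut-2-enoate, via free phenol 17 (not isolated)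
Conditions: Pd(PPh3)4 (5 mol %), morpholine (1.2 equiv), THF, rt; then Et3N, DMAP (cat.), tigloyl chloride (1.5 equiv), −20 → 0 °C
Reagents that add atoms: (2E)-2-methylbut-2-enoyl chloride, C/C=C(\C)C(Cl)=O
Why: Tsuji–Trost-type deallylation, in which zerovalent palladium ionises the aryl allyl ether and morpholine captures the π-allyl fragment, followed in the same flask by DMAP-catalysed acylation of phenol 17; immediate acylation at low temperature should outpace attack of the phenol on the oxirane and should keep the E geometry of the enoate.

## Compound list

1 | 4-methoxy-3-methylphenol | COc1ccc(O)cc1C | starting material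
2 | 2-iodo-4-methoxy-5-methylphenol | COc1cc(I)c(O)cc1C | intermediate
3 | 1-iodo-5-methoxy-4-methyl-2-(prop-2-enyloxy)benzene | C=CCOc1cc(C)c(OC)cc1I | intermediate
4 | diethyl propanedioate (diethyl malonate) | CCOC(=O)CC(=O)OCC | starting material
5 | diethyl 2-[5-methoxy-4-methyl-2-(prop-2-enyloxy)phenyl]propanedioate | CCOC(=O)C(C(=O)OCC)c1cc(OC)c(C)cc1OCC=C | intermediate
6 | 2-[5-methoxy-4-methyl-2-(prop-2-enyloxy)phenyl]propane-1,3-diol | OCC(CO)c1cc(OC)c(C)cc1OCC=C | intermediate
7 | racemic 3-[tert-butyl(dimethyl)silyl]oxy-2-[5-methoxy-4-methyl-2-(prop-2-enyloxy)phenyl]propan-1-ol | C=CCOc1cc(C)c(OC)cc1C(CO)CO[Si](C)(C)C(C)(C)C | intermediate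
8 | racemic 3-[tert-butyl(dimethyl)silyl]oxy-2-[5-methoxy-4-methyl-2-(prop-2-enyloxy)phenyl]propanal | C=CCOc1cc(C)c(OC)cc1C(C=O)CO[Si](C)(C)C(C)(C)C | intermediate
9 | dibenzoyl peroxide | O=C(OOC(=O)c1ccccc1)c1ccccc1 | starting material
10 | (2S)-1-[tert-butyl(dimethyl)silyl]oxy-2-[5-methoxy-4-methyl-2-(prop-2-enyloxy)phenyl]-3-oxopropan-2-yl benzoate | C=CCOc1cc(C)c(OC)cc1[C@](OC(=O)c1ccccc1)(CO[Si](C)(C)C(C)(C)C)C=O | intermediate
11 | (2R)-1-[tert-butyl(dimethyl)silyl]oxy-3-hydroxy-2-[5-methoxy-4-methyl-2-(prop-2-enyloxy)phenyl]propan-2-yl benzoate | C=CCOc1cc(C)c(OC)cc1[C@](OC(=O)c1ccccc1)(CO[Si](C)(C)C(C)(C)C)CO | intermediate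
12 | (2S)-1-[tert-butyl(dimethyl)silyl]oxy-2-[5-methoxy-4-methyl-2-(prop-2-enyloxy)phenyl]-3-[(4-methylphenyl)sulfonyloxy]propan-2-yl benzoate | C=CCOc1cc(C)c(OC)cc1[C@](OC(=O)c1ccccc1)(CO[Si](C)(C)C(C)(C)C)COS(=O)(=O)c1ccc(C)cc1 | intermediate
13 | potassium (2S)-1-[tert-butyl(dimethyl)silyl]oxy-2-[5-methoxy-4-methyl-2-(prop-2-enyloxy)phenyl]-3-[(4-methylphenyl)sulfonyloxy]propan-2-olate | C=CCOc1cc(C)c(OC)cc1[C@]([O-])(CO[Si](C)(C)C(C)(C)C)COS(=O)(=O)c1ccc(C)cc1.[K+] | intermediate
14 | tert-butyl{[(2R)-2-[5-methoxy-4-methyl-2-(prop-2-enyloxy)phenyl]oxiran-2-yl]methoxy}dimethylsilane | C=CCOc1cc(C)c(OC)cc1[C@]1(CO[Si](C)(C)C(C)(C)C)CO1 | intermediate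
15 | [(2S)-2-[5-methoxy-4-methyl-2-(prop-2-enyloxy)phenyl]oxiran-2-yl]methanol | C=CCOc1cc(C)c(OC)cc1[C@]1(CO)CO1 | intermediate
16 | [(2R)-2-[5-methoxy-4-methyl-2-(prop-2-enyloxy)phenyl]oxiran-2-yl]methyl 3-methylbutanoate | C=CCOc1cc(C)c(OC)cc1[C@]1(COC(=O)CC(C)C)CO1 | intermediate
17 | [(2R)-2-(2-hydroxy-5-methoxy-4-methylphenyl)oxiran-2-yl]methyl 3-methylbutanoate | Oc1cc(C)c(OC)cc1[C@]1(COC(=O)CC(C)C)CO1 | intermediate
18 | 2-[(2R)-2-{[(3-methylbutanoyl)oxy]methyl}oxiran-2-yl]-4-methoxy-5-methylphenyl (2E)-2-methylbut-2-enoate | C/C=C(\C)C(=O)Oc1cc(C)c(OC)cc1[C@]1(COC(=O)CC(C)C)CO1 | target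

## Step count and risk

Total step count: 13. Longest linear sequence: 13 steps, from 1 to 18; the route is fully linear, with 4 and 9 entering as reagent-like starting materials.

**Step 7 (key step).** Three things can go wrong.
- The enamine can lose silanolate from the β-position, giving a conjugated iminium ion and then the 2-arylacrolein, so that substrate is consumed without C–O bond formation.
- The facial discrimination may be poor if the enamine is not formed as one geometric isomer, because the ortho-substituted aryl ring and the CH2OSi arm are closer in size than aryl and methyl.
- The peroxide can oxidise the catalyst at its primary nitrogen and stall turnover.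

The fallback abandons the enamine chemistry and sets the centre by reagent-controlled epoxidation. It sets out from 5. The sodium enolate of 5 (NaH, 1,2-dimethoxyethane) is reduced with LiAlH4 at reflux, which proceeds with elimination and should give 2-[5-methoxy-4-methyl-2-(prop-2-enyloxy)phenyl]prop-2-en-1-ol F1. Sharpless asymmetric epoxidation of F1 (catalytic Ti(OiPr)4, L-(+)-diethyl tartrate, t-BuOOH, 4 Å molecular sieves, CH2Cl2, −20 °C) should deliver the oxygen to the face that gives the (2S)-oxiranylmethanol, so the route is rejoined at 15. The ether alkene of the allyl group is not an allylic alcohol and is left alone. This path is shorter, but it is held in reserve because the electron-rich 2-aryl glycidol is exposed to Lewis-acidic tetravalent titanium.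

**Step 13.** The liberated phenol may open the neighbouring oxirane, either by attack on the ring CH2 to a dihydrobenzofuranol or by assisting ionisation of the benzylic C–O bond, before it is acylated. Palladium may isomerise the aryl oxirane. The acid chloride may be deconjugated through a vinylketene by the amine base. The fallback never liberates a phenol. It sets out from 16, which is treated with Pd(PPh3)4 (catalytic) and Bu3SnH in CH2Cl2 at room temperature. Hydrostannolysis of the aryl allyl ether should give [(2R)-2-(5-methoxy-4-methyl-2-tributylstannyloxyphenyl)oxiran-2-yl]methyl 3-methylbutanoate F2 and propene. F2 is a covalent, non-basic stannyl ether that is acylated directly by tigloyl chloride added after the hydride has been consumed, which returns to the route at 18.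

**Step 8.** The benzoyl group may shift from the tertiary to the new primary oxygen through a five-membered ortho ester anion, which would leave a tertiary alcohol that the tosylation of step 9 no longer differentiates. A shift of silicon between the two primary oxygens would interconvert the enantiomers. The fallback removes the benzoate at once, so that both benzoate regioisomers converge. It sets out from 10, which is treated with LiAlH4 in THF at −78 → 0 °C; this reduces the aldehyde and cleaves the benzoate and should give (2R)-3-[tert-butyl(dimethyl)silyl]oxy-2-[5-methoxy-4-methyl-2-(prop-2-enyloxy)phenyl]propane-1,2-diol F3. Tin-catalysed regioselective sulfonylation of the primary hydroxyl group (TsCl, Et3N, catalytic Bu2SnO, CH2Cl2) should give (2S)-3-[tert-butyl(dimethyl)silyl]oxy-2-hydroxy-2-[5-methoxy-4-methyl-2-(prop-2-enyloxy)phenyl]propyl 4-methylbenzenesulfonate F4. K2CO3 in MeOH deprotonates F4 to alkoxide 13, where the route is rejoined and closes to 14 as in step 10.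

**Step 4.** Hydride may deprotonate the acidic aryl malonate instead of reducing it; the enolate then eliminates and is over-reduced, which diverts material to allylic and saturated mono-alcohols. The fallback builds the second arm by C–C bond formation on an arylacetic acid. It sets out from 5, which is saponified (NaOH, aqueous EtOH) and decarboxylated on acidification and gentle warming to [5-methoxy-4-methyl-2-(prop-2-enyloxy)phenyl]acetic acid F5. The magnesium enediolate of F5 (2.2 equiv iPrMgCl, THF) is hydroxymethylated with formaldehyde in an Ivanov reaction to racemic 3-hydroxy-2-[5-methoxy-4-methyl-2-(prop-2-enyloxy)phenyl]propanoic acid F6. Reduction of F6 with LiAlH4, now free of the malonate acidity problem, returns to the route at 6.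

## Further compounds

F1 | step 7 | 2-[5-methoxy-4-methyl-2-(prop-2-enyloxy)phenyl]prop-2-en-1-ol | C=CCOc1cc(C)c(OC)cc1C(=C)CO
F2 | step 13 | [(2R)-2-(5-methoxy-4-methyl-2-tributylstannyloxyphenyl)oxiran-2-yl]methyl 3-methylbutanoate | CCCC[Sn](CCCC)(CCCC)Oc1cc(C)c(OC)cc1[C@]1(COC(=O)CC(C)C)CO1
F3 | step 8 | (2R)-3-[tert-butyl(dimethyl)silyl]oxy-2-[5-methoxy-4-methyl-2-(prop-2-enyloxy)phenyl]propane-1,2-diol | C=CCOc1cc(C)c(OC)cc1[C@](O)(CO[Si](C)(C)C(C)(C)C)CO
F4 | step 8 | (2S)-3-[tert-butyl(dimethyl)silyl]oxy-2-hydroxy-2-[5-methoxy-4-methyl-2-(prop-2-enyloxy)phenyl]propyl 4-methylbenzenesulfonate | C=CCOc1cc(C)c(OC)cc1[C@](O)(CO[Si](C)(C)C(C)(C)C)COS(=O)(=O)c1ccc(C)cc1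
F5 | step 4 | [5-methoxy-4-methyl-2-(prop-2-enyloxy)phenyl]acetic acid | OC(=O)Cc1cc(OC)c(C)cc1OCC=C
F6 | step 4 | racemic 3-hydroxy-2-[5-methoxy-4-methyl-2-(prop-2-enyloxy)phenyl]propanoic acid | OCC(C(O)=O)c1cc(OC)c(C)cc1OCC=C
A1 | alternative 1 | [(2R)-2-(2-hydroxy-5-methoxy-4-methylphenyl)oxiran-2-yl]methyl 3-methylbutanoate | Oc1cc(C)c(OC)cc1[C@]1(COC(=O)CC(C)C)CO1
A2 | alternative 1 | pentacarbonyl[methoxy(prop-1-en-2-yl)methylidene]chromium, Cr(CO)5[C(OCH3)C(CH3)=CH2] | COC(C(C)=C)=[Cr].[C-]#[O+].[C-]#[O+].[C-]#[O+].[C-]#[O+].[C-]#[O+]
A3 | alternative 1 | [(2R)-2-ethynyloxiran-2-yl]methyl 3-methylbutanoate | C#C[C@]1(COC(=O)CC(C)C)CO1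
A4 | alternative 2 | [(2S)-2-(5-methoxy-4-methyl-2-triisopropylsilyloxyphenyl)oxiran-2-yl]methanol | CC(C)[Si](Oc1cc(C)c(OC)cc1[C@]1(CO)CO1)(C(C)C)C(C)C
A5 | alternative 2 | (2R)-2-(5-methoxy-4-methyl-2-triisopropylsilyloxyphenyl)oxirane | CC(C)[Si](Oc1cc(C)c(OC)cc1[C@@H]1CO1)(C(C)C)C(C)C
A6 | alternative 2 | formaldehyde | C=O
A7 | alternative 3 | tert-butyl{[(2R)-2-[5-methoxy-4-methyl-2-(prop-2-enyloxy)phenyl]oxiran-2-yl]methoxy}dimethylsilane | C=CCOc1cc(C)c(OC)cc1[C@]1(CO[Si](C)(C)C(C)(C)C)CO1
A8 | alternative 3 | 2-[tert-butyl(dimethyl)silyl]oxy-1-[5-methoxy-4-methyl-2-(prop-2-enyloxy)phenyl]ethan-1-one | C=CCOc1cc(C)c(OC)cc1C(=O)CO[Si](C)(C)C(C)(C)C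
A9 | alternative 3 | dimethylsulfoxonium methylide | C[S+](C)(=O)[CH2-]
A10 | alternative 3 | LaLi3(binaphthoxide)3, trilithium lanthanum tris(1,1'-binaphthalene-2,2'-diolate), one axial enantiomer (axial configuration not expressed in the string) | [La+3].[Li+].[Li+].[Li+].[O-]c1ccc2ccccc2c1-c1c([O-])ccc2ccccc12.[O-]c1ccc2ccccc2c1-c1c([O-])ccc2ccccc12.[O-]c1ccc2ccccc2c1-c1c([O-])ccc2ccccc12
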